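Readings and results were generated by integration with made-up constants, and the scatter is random.

**No empty flask.** Rule out Z first: gamma stands at 26.3 % of Z at 60.0 min, so it cannot have stopped for want of Z. Its X moves 0.6 percentage points from 25.0 min to 60.0 min, against a scatter of 0.5 points.

| flask | Z | L | Q | G | remark | time |
|---|---|---|---|---|---|---|
| alpha | 0.30 M | 0.30 M | 0.90 M | 0.36 mM | the very flask that is asked about, followed so far |  |
| gamma | 0.45 M | 0.45 M | 0.90 M | 0.36 mM | run made earlier |  |
| flask | 0.30 M | 0.30 M | 0.900 M | 0.36 mM |  | 1.5 h |

| run | time / min | Z / % | X / % |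
|---|---|---|---|
| alpha | 0.833 | 44.5 | 5.3 |
| alpha | 1.33 | 42.8 | 7.3 |
| alpha | 2.50 | 37.9 | 11.8 |
| alpha | 4.00 | 34.2 | 15.4 |
| alpha | 6.00 | 31.7 | 18.3 |
| alpha | 10.0 | 29.1 | 21.9 |
| gamma | 5.00 | 33.4 | 16.4 |
| gamma | 8.00 | 31.4 | 18.6 |
| gamma | 15.0 | 27.5 | 22.2 |
| gamma | 25.0 | 27.6 | 23.5 |
| gamma | 40.0 | 26.1 | 23.6 |
| gamma | 60.0 | 26.3 | 24.1 |

(each reading ± 0.5 percentage points)

- G is single-handed; Z and L are mirror images of each other, charged as a racemate, each of them at the stated concentration
- the numbers in the tables scatter by 0.5 percentage points (one standard deviation)
- the reaction counts as stopped when no species that holds the Z and L together changes by six tenths of a point or more over the second half of the time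

- which holds at 1.5 h: what has brought the reaction to rest, or that it has not come to rest (it is still moving / forward and back rates have come level / no working catalyst is left / Q has run out first / all of Z has reacted)
- how much of the Z and L together has reacted by 1.5 h
- how much X there is at 1.5 h, in percent of the Z and L together charged
- how much L there is at 1.5 h, in percent of the Z and L together charged

**Frozen clock.** Treat Z as a pseudo-first-order decay whose rate constant runs down. Charged Z is half of the percentage base. Gamma ends at 0.642 on the natural log of charged [Z] over present [Z], the reach: the count of time constants Z has gone through. Alpha's reach at 10.0 min is 0.541, between gamma's 0.465 at 8.00 min and 0.598 at 15.0 min, though [Z] starts at 0.30 M in alpha and 0.45 M in gamma. So read the reach as one curve in time for both charges of Z.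

**Next run.** Leave alpha as charged until 1.5 h; its Q and G match gamma's, so carry the reach over. My reckoning gives X 23.7 %. Add one reading of L at the end, because neither run followed L. I commit to no figure for L and to none of the listed ends: the readings follow neither Q nor G.

**The forecast.** It says no working catalyst is left, with conversion 25 %, X 24 % and L 49 %. Its grounds: “That looks like time-based catalyst death”. On X it stands with my reckoning; on the end state and on L it commits where I do not.

**The result.** At 1.5 h, alpha gives: Q has run out first. Q stands at 0.074 % of its charge, less than Z at 48 % and L at 77 % of theirs. Conversion is 37.6 %, X 26.1 % and L 38.5 %, against the forecast's 49 %.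

    Q → J (k = 0.00120 s⁻¹)
    Q + G + Z → G + X (k = 7.60 M⁻² s⁻¹)
    2 G → E (k = 3.70 M⁻¹ s⁻¹)
    Q + G + L → G + D (k = 2.70 M⁻² s⁻¹)

**Second flask.** Alpha's Z of 23.9 % at 1.50 h makes its reach 0.737. Now take the neighbour with G cut to 9.0 × 10⁻⁵ M, a quarter of alpha's charge, the other charges and the time held. Its Q falls as well, to 0.0916 % of its charge at 1.50 h, but its reach is 0.323, less than alpha's. In that neighbour Z stands at 36.2 % and X at 13.8 %.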